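**Strategy**

The target is a trans-fused 14,15-dinorlabdane (ring A: C1–C5, C10; ring B: C5–C10). The route rests on opening ring B at C8–C9: the exocyclic C8=C17 methylene flanked by the C9 methine is read as the trace of a vinyl radical, born from a terminal alkyne C8≡C17, that has added to C9 of a C9=C11 alkene. One tin-radical-mediated 6-exo enyne cyclization therefore closes ring B, sets C9 and turns the alkyne into the methylene. Its precursor is a fully substituted ring A cyclohexanone, built by an enantioselective Diels–Alder reaction, that carries a propargylic silyl ether arm on C5 and a (Z)-alkenyl ketal arm on C10.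

Key step: step 15

Remark: locants C1–C20 are the labdane positions of the target (C17 = exocyclic methylene carbon, C18 = C4 methyl, C19 = acetoxymethyl carbon, C20 = C10 methyl); β is the face of C20, α the opposite face.

**Route**

Step 1
Reactants: 1 methylglyoxal (aqueous solution)
Product: 2 tert-butyl (2E)-4-oxopent-2-enoate
Conditions: Ph3P=CHCO2t-Bu, CH2Cl2, 0 °C → rt
Reagents that add atoms: tert-butyl (triphenylphosphoranylidene)acetate, CC(C)(C)OC(=O)C=P(c1ccccc1)(c1ccccc1)c1ccccc1
Why: Wittig olefination; the stabilized ylide reacts only at the aldehyde carbonyl and should give the (E)-enoate.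

Step 2
Reactants: 2 tert-butyl (2E)-4-oxopent-2-enoate
Product: 3 tert-butyl (2E)-4-[(triisopropylsilyl)oxy]penta-2,4-dienoate
Conditions: i-Pr3SiOTf, Et3N, CH2Cl2, 0 °C
Reagents that add atoms: triisopropylsilyl trifluoromethanesulfonate, CC(C)[Si](OS(=O)(=O)C(F)(F)F)(C(C)C)C(C)C
Why: Silyl enol ether formation by soft enolization; the methyl group is the only enolizable position, so O-silylation should give the 2-silyloxy diene.

Step 3
Reactants: 4 2,2-dimethoxyacetaldehyde (aqueous solution)
Product: 6 ethyl (2E)-2-methyl-4-oxobut-2-enoate, via acetal ester 5 (not isolated)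
Conditions: Ph3P=C(CH3)CO2Et, CH2Cl2, rt; then 1 M HCl, THF, rt
Reagents that add atoms: ethyl 2-(triphenylphosphoranylidene)propanoate, CCOC(=O)C(C)=P(c1ccccc1)(c1ccccc1)c1ccccc1; water, O
Why: Wittig olefination with the α-methyl stabilized ylide should give the (E)-trisubstituted enoate, and mild acid then hydrolyses the dimethyl acetal to the aldehyde.

Step 4
Reactants: 3 tert-butyl (2E)-4-[(triisopropylsilyl)oxy]penta-2,4-dienoate; 6 ethyl (2E)-2-methyl-4-oxobut-2-enoate
Product: 7 3-tert-butyl 1-ethyl (1S,2S,3S)-2-formyl-1-methyl-5-[(triisopropylsilyl)oxy]cyclohex-4-ene-1,3-dicarboxylate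
Conditions: B-(o-tolyl)oxazaborolidinium triflimide, [C24H25BNO][N(SO2CF3)2] (from α,α-diphenylprolinol, tri-o-tolylboroxine and (CF3SO2)2NH; 20 mol %; whichever enantiomer leads to the (1S,2S,3S) adduct), CH2Cl2, −78 → −40 °C
Reagents that add atoms: none
Why: Catalytic enantioselective Diels–Alder reaction: the boron Lewis acid binds the formyl group so that C10 (β to CHO) pairs with the nucleophilic CH2 terminus of the 2-silyloxy diene, suprafacial addition to the (E)-dienophile places the C5 formyl group trans to the ethyl ester and cis to the methyl group on C10, and the chiral cation shields one enantioface so that C5 and C10 are set in the absolute sense shown (the catalyst enantiomer that gives this sense is chosen by trial; the endo-derived C4 configuration is of no consequence because C4 is enolized in step 6).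

Step 5
Reactants: 7 Diels–Alder aldehyde
Product: 8 methyl enol ether (C5–CH=CH–OCH3, E/Z mixture)
Conditions: Ph3P(CH2OCH3)Cl, KN(SiMe3)2, THF, −78 → 0 °C
Reagents that add atoms: (methoxymethyl)triphenylphosphonium chloride, COC[P+](c1ccccc1)(c1ccccc1)c1ccccc1.[Cl-]
Why: Wittig methoxymethylenation adds C7 as a masked aldehyde without touching the esters or the silyl enol ether, the ylide being added cold to avoid epimerization at C5.

Step 6
Reactants: 8 methyl enol ether
Product: 9 C4-methylated diester (4α-CH3, 4β-CO2t-Bu)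
Conditions: LiN(i-Pr)2, THF, −78 °C; CH3I, −78 → −20 °C
Reagents that add atoms: iodomethane, CI
Why: Ester enolate alkylation: only C4 carries an acidic hydrogen (the ethyl ester has no α-hydrogen), and iodomethane should enter anti to the vicinal C5 side chain, which stands pseudo-axial to avoid A(1,3) strain with the exocyclic enolate, so the quaternary centre carries 4α-methyl and 4β-ester.

Step 7
Reactants: 9 C4-methylated diester
Product: 10 C7 aldehyde (C5–CH2–CHO)
Conditions: oxalic acid (cat.), THF/H2O, 0 °C → rt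
Reagents that add atoms: water, O
Why: Acid-catalysed enol ether hydrolysis; C-protonation of the alkyl enol ether is faster than that of the less basic, shielded triisopropylsilyl enol ether next to quaternary C4, so only the side-chain aldehyde should be released.

Step 8
Reactants: 10 C7 aldehyde
Product: 12 (7R)-propargylic alcohol, via trimethylsilyl alkynol 11 (not isolated)
Conditions: Me3SiC≡CH, ZnMe2, (S,S)-ProPhenol (20 mol %), Ph3P=O (40 mol %), toluene, 0 °C; then K2CO3, MeOH, 0 °C
Reagents that add atoms: ethynyltrimethylsilane, C#C[Si](C)(C)C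
Why: Catalytic asymmetric alkynylation of the aldehyde (dinuclear zinc–ProPhenol catalyst) sets the C7 carbinol as R by reagent control, the ligand enantiomer being chosen for that sense, and methanolysis then cleaves the alkynyl C–Si bond.

Step 9
Reactants: 12 (7R)-propargylic alcohol
Product: 13 C7 tert-butyldimethylsilyl ether
Conditions: t-BuMe2SiCl, imidazole, DMF, rt
Reagents that add atoms: tert-butyldimethylsilyl chloride, CC(C)(C)[Si](C)(C)Cl
Why: Silyl ether formation protects O7 for the hydride steps and the acetylation that follow.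

Step 10
Reactants: 13 C7 silyl ether
Product: 14 C9 aldehyde (CHO on C10)
Conditions: i-Bu2AlH, CH2Cl2, −78 °C; Rochelle salt work-up
Reagents that add atoms: none
Why: Partial reduction of an ester to an aldehyde; at −78 °C the aluminium hemiacetal of the neopentyl ethyl ester survives until work-up, and the more hindered tert-butyl ester is not attacked.

Step 11
Reactants: 14 C9 aldehyde
Product: 15 (Z)-alkenyl dioxolane (C9=C11)
Conditions: [2-(2-methyl-1,3-dioxolan-2-yl)ethyl]triphenylphosphonium bromide, KN(SiMe3)2, THF, −78 → 0 °C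
Reagents that add atoms: [2-(2-methyl-1,3-dioxolan-2-yl)ethyl]triphenylphosphonium bromide, CC1(CC[P+](c2ccccc2)(c2ccccc2)c2ccccc2)OCCO1.[Br-]
Why: Wittig olefination with the non-stabilized ylide under salt-free conditions should give the (Z)-alkene and brings in C11–C13 and C16 with the ketone masked as a dioxolane; the alkene geometry is erased when C11 becomes sp3.

Step 12
Reactants: 15 (Z)-alkenyl dioxolane
Product: 16 C19 primary alcohol
Conditions: LiAlH4, THF, 0 °C → rt
Reagents that add atoms: none
Why: LiAlH4 reduction of the tert-butyl ester to the primary alcohol; silyl enol ether, silyl ether, dioxolane, alkyne and alkene are inert to hydride.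

Step 13
Reactants: 16 C19 primary alcohol
Product: 17 C19 acetate
Conditions: Ac2O, pyridine, 4-(dimethylamino)pyridine (cat.), CH2Cl2, rt
Reagents that add atoms: acetic anhydride, CC(=O)OC(C)=O
Why: Acetylation of the only free hydroxyl group installs the C19 acetate of the target.

Step 14
Reactants: 17 C19 acetate
Product: 18 ring A ketone (cyclization precursor)
Conditions: Bu4NF, AcOH, THF, −20 °C
Reagents that add atoms: none
Why: Fluoride-induced cleavage of the silyl enol ether, far faster than that of the secondary alkyl silyl ether under buffered conditions, should release the C2 ketone by protonation at C3.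

Step 15
Reactants: 18 ring A ketone (cyclization precursor)
Product: 20 trans-fused methylene decalone, via vinylstannane 19 (not isolated)
Conditions: Bu3SnH (syringe pump), azobis(isobutyronitrile) (cat.), benzene (high dilution), 80 °C; then SiO2, CH2Cl2, rt
Reagents that add atoms: none
Why: Bu3Sn• adds reversibly to the terminal alkyne carbon C17; the β-stannyl vinyl radical at C8 attacks C9 of the C9=C11 alkene, the secondary C11 radical takes hydrogen from Bu3SnH to carry the chain, and silica gel protodestannylates the exocyclic vinylstannane to the C8=C17 methylene. The closest known reaction type is the tin-radical-mediated enyne (vinyl radical) cyclization. Ring B closes in the 6-exo-trig mode. C9 is set in a chair-like transition state whose trans ring fusion is fixed by the trans-diequatorial arms on C5 and C10; the C11 chain takes the pseudo-equatorial position because the pseudo-axial alternative would run into the axial 7α-silyloxy group and H5, so H9 should end α. The step needs 6-exo rather than 7-endo closure and ring closure faster than hydrogen transfer to the vinyl radical; the chair-like six-membered transition state and slow addition of Bu3SnH at high dilution secure this, while stannyl radical addition to the hindered alkene is reversible and unproductive.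

Step 16
Reactants: 20 trans-fused methylene decalone
Product: 21 2α-alcohol
Conditions: SmI2, H2O, THF, 0 °C → rt
Reagents that add atoms: none
Why: SmI2 reduction (single-electron, dissolving-metal type): the ketyl-derived intermediate is protonated to the thermodynamically preferred equatorial 2α-alcohol, whose oxygen avoids the syn-axial C20 methyl and C19 acetoxymethyl groups, whereas a hydride reagent would be forced onto the α face and give the axial 2β-epimer.

Step 17
Reactants: 21 2α-alcohol
Product: 22 target, 19-acetoxy-2α,7α-dihydroxy-14,15-dinorlabd-8(17)-en-13-one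
Conditions: 1 M HCl, THF, rt
Reagents that add atoms: water, O
Why: Acid hydrolysis removes the dioxolane and the secondary silyl ether in one operation, and the primary acetate and the allylic alcohol should survive these mild conditions.

**Compound list**

1 | methylglyoxal (2-oxopropanal) | CC(=O)C=O | starting material
2 | tert-butyl (2E)-4-oxopent-2-enoate | CC(=O)/C=C/C(=O)OC(C)(C)C | intermediate
3 | tert-butyl (2E)-4-[(triisopropylsilyl)oxy]penta-2,4-dienoate | C=C(O[Si](C(C)C)(C(C)C)C(C)C)/C=C/C(=O)OC(C)(C)C | intermediate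
4 | 2,2-dimethoxyacetaldehyde | COC(OC)C=O | starting material
5 | ethyl (2E)-4,4-dimethoxy-2-methylbut-2-enoate | CCOC(=O)/C(C)=C/C(OC)OC | intermediate
6 | ethyl (2E)-2-methyl-4-oxobut-2-enoate | CCOC(=O)/C(C)=C/C=O | intermediate
7 | 3-tert-butyl 1-ethyl (1S,2S,3S)-2-formyl-1-methyl-5-[(triisopropylsilyl)oxy]cyclohex-4-ene-1,3-dicarboxylate (CHO cis to the ring methyl and to CO2t-Bu, trans to CO2Et) | O=C[C@H]1[C@@H](C(=O)OC(C)(C)C)C=C(O[Si](C(C)C)(C(C)C)C(C)C)C[C@]1(C)C(=O)OCC | intermediate
8 | 3-tert-butyl 1-ethyl 2-(2-methoxyethenyl)-1-methyl-5-[(triisopropylsilyl)oxy]cyclohex-4-ene-1,3-dicarboxylate (ring stereocentres as in 7; enol ether E/Z mixture) | COC=C[C@H]1[C@@H](C(=O)OC(C)(C)C)C=C(O[Si](C(C)C)(C(C)C)C(C)C)C[C@]1(C)C(=O)OCC | intermediate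
9 | 3-tert-butyl 1-ethyl 2-(2-methoxyethenyl)-1,3-dimethyl-5-[(triisopropylsilyl)oxy]cyclohex-4-ene-1,3-dicarboxylate (new methyl trans to the C2 side chain; 4α-CH3, 4β-CO2t-Bu) | COC=C[C@H]1[C@@](C)(C(=O)OC(C)(C)C)C=C(O[Si](C(C)C)(C(C)C)C(C)C)C[C@]1(C)C(=O)OCC | intermediate
10 | 3-tert-butyl 1-ethyl 1,3-dimethyl-2-(2-oxoethyl)-5-[(triisopropylsilyl)oxy]cyclohex-4-ene-1,3-dicarboxylate (C7 aldehyde) | O=CC[C@H]1[C@@](C)(C(=O)OC(C)(C)C)C=C(O[Si](C(C)C)(C(C)C)C(C)C)C[C@]1(C)C(=O)OCC | intermediate
11 | 3-tert-butyl 1-ethyl 2-[(2R)-2-hydroxy-4-(trimethylsilyl)but-3-yn-1-yl]-1,3-dimethyl-5-[(triisopropylsilyl)oxy]cyclohex-4-ene-1,3-dicarboxylate | C[Si](C)(C)C#C[C@H](O)C[C@H]1[C@@](C)(C(=O)OC(C)(C)C)C=C(O[Si](C(C)C)(C(C)C)C(C)C)C[C@]1(C)C(=O)OCC | intermediate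
12 | 3-tert-butyl 1-ethyl 2-[(2R)-2-hydroxybut-3-yn-1-yl]-1,3-dimethyl-5-[(triisopropylsilyl)oxy]cyclohex-4-ene-1,3-dicarboxylate | C#C[C@H](O)C[C@H]1[C@@](C)(C(=O)OC(C)(C)C)C=C(O[Si](C(C)C)(C(C)C)C(C)C)C[C@]1(C)C(=O)OCC | intermediate
13 | 3-tert-butyl 1-ethyl 2-[(2R)-2-{[tert-butyl(dimethyl)silyl]oxy}but-3-yn-1-yl]-1,3-dimethyl-5-[(triisopropylsilyl)oxy]cyclohex-4-ene-1,3-dicarboxylate | C#C[C@H](O[Si](C)(C)C(C)(C)C)C[C@H]1[C@@](C)(C(=O)OC(C)(C)C)C=C(O[Si](C(C)C)(C(C)C)C(C)C)C[C@]1(C)C(=O)OCC | intermediate
14 | tert-butyl 6-[(2R)-2-{[tert-butyl(dimethyl)silyl]oxy}but-3-yn-1-yl]-5-formyl-1,5-dimethyl-3-[(triisopropylsilyl)oxy]cyclohex-2-ene-1-carboxylate (C9 aldehyde) | C#C[C@H](O[Si](C)(C)C(C)(C)C)C[C@H]1[C@@](C)(C(=O)OC(C)(C)C)C=C(O[Si](C(C)C)(C(C)C)C(C)C)C[C@]1(C)C=O | intermediate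
15 | tert-butyl 6-[(2R)-2-{[tert-butyl(dimethyl)silyl]oxy}but-3-yn-1-yl]-1,5-dimethyl-5-[(1Z)-3-(2-methyl-1,3-dioxolan-2-yl)prop-1-en-1-yl]-3-[(triisopropylsilyl)oxy]cyclohex-2-ene-1-carboxylate | C#C[C@H](O[Si](C)(C)C(C)(C)C)C[C@H]1[C@@](C)(C(=O)OC(C)(C)C)C=C(O[Si](C(C)C)(C(C)C)C(C)C)C[C@]1(C)/C=C\CC1(C)OCCO1 | intermediate
16 | {6-[(2R)-2-{[tert-butyl(dimethyl)silyl]oxy}but-3-yn-1-yl]-1,5-dimethyl-5-[(1Z)-3-(2-methyl-1,3-dioxolan-2-yl)prop-1-en-1-yl]-3-[(triisopropylsilyl)oxy]cyclohex-2-en-1-yl}methanol (C19 alcohol) | C#C[C@H](O[Si](C)(C)C(C)(C)C)C[C@H]1[C@@](C)(CO)C=C(O[Si](C(C)C)(C(C)C)C(C)C)C[C@]1(C)/C=C\CC1(C)OCCO1 | intermediate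
17 | acetate of 16 (C19 acetate) | C#C[C@H](O[Si](C)(C)C(C)(C)C)C[C@H]1[C@@](C)(COC(C)=O)C=C(O[Si](C(C)C)(C(C)C)C(C)C)C[C@]1(C)/C=C\CC1(C)OCCO1 | intermediate
18 | {2-[(2R)-2-{[tert-butyl(dimethyl)silyl]oxy}but-3-yn-1-yl]-1,3-dimethyl-3-[(1Z)-3-(2-methyl-1,3-dioxolan-2-yl)prop-1-en-1-yl]-5-oxocyclohexyl}methyl acetate (ring A ketone; stereocentres as in SMILES) | C#C[C@H](O[Si](C)(C)C(C)(C)C)C[C@H]1[C@@](C)(COC(C)=O)CC(=O)C[C@]1(C)/C=C\CC1(C)OCCO1 | intermediate
19 | 17-(tributylstannyl) derivative of 20 (exocyclic vinylstannane, E/Z mixture) | CCCC[Sn](CCCC)(CCCC)C=C1[C@H](O[Si](C)(C)C(C)(C)C)C[C@H]2[C@@](C)(COC(C)=O)CC(=O)C[C@]2(C)[C@H]1CCC1(C)OCCO1 | intermediate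
20 | 19-acetoxy-7α-[(tert-butyldimethylsilyl)oxy]-13,13-(ethylenedioxy)-14,15-dinorlabd-8(17)-en-2-one | C=C1[C@H](O[Si](C)(C)C(C)(C)C)C[C@H]2[C@@](C)(COC(C)=O)CC(=O)C[C@]2(C)[C@H]1CCC1(C)OCCO1 | intermediate
21 | 19-acetoxy-7α-[(tert-butyldimethylsilyl)oxy]-13,13-(ethylenedioxy)-14,15-dinorlabd-8(17)-en-2α-ol | C=C1[C@H](O[Si](C)(C)C(C)(C)C)C[C@H]2[C@@](C)(COC(C)=O)C[C@H](O)C[C@]2(C)[C@H]1CCC1(C)OCCO1 | intermediate
22 | 19-acetoxy-2α,7α-dihydroxy-14,15-dinorlabd-8(17)-en-13-one (CNP0139304.2) | C=C1[C@H](O)C[C@H]2[C@@](C)(COC(C)=O)C[C@H](O)C[C@]2(C)[C@H]1CCC(C)=O | target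

**Step count and risks**

Total step count: 17. Longest linear sequence: 16 (steps 1, 2 and 4–17; step 3 is the convergent branch).

Steps most likely to fail:

1. Step 15 (key step). Hydrogen transfer from Bu3SnH to the vinyl radical may outrun ring closure (plain hydrostannation). The cyclized homoallylic radical may also enlarge the ring through a cyclopropylcarbinyl shift, or facial control at C9 may be incomplete. The fallback sets out from 18 and comes back at 20 without any new compound. It is a palladium-hydride reductive enyne cyclization (Pd2(dba)3·CHCl3, P(o-tol)3, AcOH, Et3SiH, toluene). Hydropalladation of the terminal alkyne places palladium on C8, syn-carbopalladation of C9=C11 forms C8–C9 in the same 6-exo sense, and the silane reduces the C11–Pd bond. This two-electron path has no radical rearrangement channel.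

2. Step 4. The ester-deactivated diene may add too slowly to the β,β-disubstituted enal, or the catalyst may discriminate the enantiofaces incompletely. The fallback sets out from 6 and comes back at 7, using auxiliary control instead of catalyst control. Oxidation with NaClO2/NaH2PO4/2-methyl-2-butene gives (2E)-4-ethoxy-3-methyl-4-oxobut-2-enoic acid F1. Its pivaloyl mixed anhydride (t-BuCOCl, Et3N) is acylated onto the lithium salt of (S)-4-benzyloxazolidin-2-one to give the N-enoyl imide F2. The Et2AlCl-promoted Diels–Alder reaction of F2 with diene 3 runs through the chelated s-cis imide, whose benzyl group shields one face, and should give the imide adduct F3. LiBH4 removes the auxiliary reductively to give the primary alcohol F4, and Dess–Martin periodinane oxidizes F4 to 7.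

3. Step 7. The ring silyl enol ether may be lost during the acid hydrolysis, which would unmask the C2 ketone too early. The fallback sets out from 7 and comes back at 10, and avoids both the enol ether and acid. Methylenation with Ph3P=CH2 (from Ph3PCH3Br and KN(SiMe3)2) gives the vinyl compound F5. LiN(i-Pr)2/CH3I methylation at C4, as in step 6, gives the methylated vinyl diester F6. Chemoselective hydroboration of the monosubstituted alkene with 9-BBN and oxidation with NaBO3·4H2O give the primary alcohol F7, and Dess–Martin periodinane oxidizes F7 to aldehyde 10.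

Further compounds
F0 | step 15 | none | none
F1 | step 4 | (2E)-4-ethoxy-3-methyl-4-oxobut-2-enoic acid | CCOC(=O)/C(C)=C/C(=O)O
F2 | step 4 | ethyl (2E)-4-[(4S)-4-benzyl-2-oxo-1,3-oxazolidin-3-yl]-2-methyl-4-oxobut-2-enoate | CCOC(=O)/C(C)=C/C(=O)N1[C@@H](Cc2ccccc2)COC1=O
F3 | step 4 | 3-tert-butyl 1-ethyl 2-{[(4S)-4-benzyl-2-oxo-1,3-oxazolidin-3-yl]carbonyl}-1-methyl-5-[(triisopropylsilyl)oxy]cyclohex-4-ene-1,3-dicarboxylate (ring stereocentres as in 7) | O=C([C@H]1[C@@H](C(=O)OC(C)(C)C)C=C(O[Si](C(C)C)(C(C)C)C(C)C)C[C@]1(C)C(=O)OCC)N1[C@@H](Cc2ccccc2)COC1=O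
F4 | step 4 | 3-tert-butyl 1-ethyl 2-(hydroxymethyl)-1-methyl-5-[(triisopropylsilyl)oxy]cyclohex-4-ene-1,3-dicarboxylate (ring stereocentres as in 7) | OC[C@H]1[C@@H](C(=O)OC(C)(C)C)C=C(O[Si](C(C)C)(C(C)C)C(C)C)C[C@]1(C)C(=O)OCC
F5 | step 7 | 3-tert-butyl 1-ethyl 2-ethenyl-1-methyl-5-[(triisopropylsilyl)oxy]cyclohex-4-ene-1,3-dicarboxylate (ring stereocentres as in 7) | C=C[C@H]1[C@@H](C(=O)OC(C)(C)C)C=C(O[Si](C(C)C)(C(C)C)C(C)C)C[C@]1(C)C(=O)OCC
F6 | step 7 | 3-tert-butyl 1-ethyl 2-ethenyl-1,3-dimethyl-5-[(triisopropylsilyl)oxy]cyclohex-4-ene-1,3-dicarboxylate (ring stereocentres as in 9) | C=C[C@H]1[C@@](C)(C(=O)OC(C)(C)C)C=C(O[Si](C(C)C)(C(C)C)C(C)C)C[C@]1(C)C(=O)OCC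
F7 | step 7 | 3-tert-butyl 1-ethyl 2-(2-hydroxyethyl)-1,3-dimethyl-5-[(triisopropylsilyl)oxy]cyclohex-4-ene-1,3-dicarboxylate (ring stereocentres as in 9) | OCC[C@H]1[C@@](C)(C(=O)OC(C)(C)C)C=C(O[Si](C(C)C)(C(C)C)C(C)C)C[C@]1(C)C(=O)OCC
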